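**Retrosynthetic overview**

1. The target is traced back to the (2S)-flavanone 21, which carries allyl groups in place of both prenyl groups and MOM ethers on the three phenols. The end game is MOM removal followed by a double cross-metathesis (allyl to prenyl).
2. Ring C is opened at C2–C3: 21 comes from the racemic cyclic enol acetal 19 (a 2-aryl-4-methylene-4H-1,3-benzodioxine) by a catalytic enantioselective Petasis–Ferrier-type [1,3] O-to-C rearrangement. The enabling feature is that C2 is bonded to the ring oxygen O1 and to C1′ of ring B, whose para carbon C4′ carries the chromene oxygen, so a cation at C2 is stabilized by two oxygens; C3 is the enol carbon α to the C4 ketone on ring A.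
3. 19 comes from benzodioxinone 17 by carbonyl methylenation, and 17 from salicylic acid 15 (ring A) and aldehyde 9 (ring B with the chromene ring) by acetalization.
4. Order of ring formation: the chromene ring on ring B (propargyl Claisen/electrocyclization), then the temporary 1,3-dioxinone ring, then ring C in the key step.
5. Both C-allyl groups are placed by ortho-Claisen rearrangements; they are weaker π-nucleophiles than prenyl groups and are kept until the cationic steps are over.

Key step: step 12

Assumption: the sense of induction of the chiral acid in step 12 cannot be predicted with certainty; the enantiomer of the acid that leads to the (2S)-flavanone would be identified by a test reaction.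

**Route**

Step 1
Reactants: 1 3,4-dihydroxybenzaldehyde; 2 3-chloro-3-methylbut-1-yne
Product: 3 3-hydroxy-4-[(2-methylbut-3-yn-2-yl)oxy]benzaldehyde
Conditions: K2CO3 (1.1 equiv), KI, CuI (cat.), DMF, 60 °C
Reagents that add atoms: 3-chloro-3-methylbut-1-yne, CC(C)(Cl)C#C
Why: The 4-OH para to the formyl group is the more acidic phenol, so one equivalent of base should direct this copper-assisted propargylic etherification (Williamson type) to O4.

Step 2
Reactants: 3 3-hydroxy-4-[(2-methylbut-3-yn-2-yl)oxy]benzaldehyde; 4 allyl bromide
Product: 5 3-(allyloxy)-4-[(2-methylbut-3-yn-2-yl)oxy]benzaldehyde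
Conditions: K2CO3, DMF, rt
Reagents that add atoms: allyl bromide, C=CCBr
Why: Williamson etherification of the remaining phenol with a reactive allylic halide should proceed without touching the tertiary propargyl ether.

Step 3
Reactants: 5 3-(allyloxy)-4-[(2-methylbut-3-yn-2-yl)oxy]benzaldehyde
Product: 7 7-allyl-8-hydroxy-2,2-dimethyl-2H-chromene-6-carbaldehyde, via allyloxy chromene aldehyde 6 (not isolated)
Conditions: PhNEt2, 190 °C, sealed tube
Reagents that add atoms: none
Why: The aryl propargyl ether should undergo propargyl Claisen rearrangement, 1,5-hydrogen shift and oxa-6π electrocyclization to close the chromene at its only free ortho carbon, after which the allyl ether undergoes an aromatic Claisen rearrangement to its only free ortho carbon, between the oxygen and the formyl group.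

Step 4
Reactants: 7 7-allyl-8-hydroxy-2,2-dimethyl-2H-chromene-6-carbaldehyde; 8 chloromethyl methyl ether
Product: 9 7-allyl-8-(methoxymethoxy)-2,2-dimethyl-2H-chromene-6-carbaldehyde
Conditions: NaH, MOMCl, THF–DMF, 0 °C
Reagents that add atoms: chloromethyl methyl ether, COCCl
Why: O-alkylation of the sodium phenoxide (Williamson etherification) should protect the hindered phenol as an acetal that tolerates the later Lewis and Brønsted acid steps at low temperature.

Step 5
Reactants: 10 2,4,6-trihydroxybenzoic acid; 4 allyl bromide
Product: 11 allyl 4-(allyloxy)-2,6-dihydroxybenzoate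
Conditions: allyl bromide (2.05 equiv), K2CO3 (2.2 equiv), DMF, 0 °C to rt
Reagents that add atoms: allyl bromide, C=CCBr
Why: SN2 O-alkylation should take place at the carboxylate and at the para phenoxide, the most acidic phenol, while the two ortho hydroxyls are held back by hydrogen bonds to the carboxyl group.

Step 6
Reactants: 11 allyl 4-(allyloxy)-2,6-dihydroxybenzoate; 8 chloromethyl methyl ether
Product: 12 allyl 4-(allyloxy)-2-hydroxy-6-(methoxymethoxy)benzoate
Conditions: MOMCl (1.1 equiv), K2CO3, acetone, rt
Reagents that add atoms: chloromethyl methyl ether, COCCl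
Why: Williamson etherification of one of the two equivalent ortho hydroxyls should stop at the mono-ether, because the remaining hydroxyl is then locked in a strong hydrogen bond to the ester carbonyl.

Step 7
Reactants: 12 allyl 4-(allyloxy)-2-hydroxy-6-(methoxymethoxy)benzoate
Product: 13 allyl 3-allyl-2,4-dihydroxy-6-(methoxymethoxy)benzoate
Conditions: PhNEt2, 190 °C
Reagents that add atoms: none
Why: The aromatic Claisen rearrangement is expected to deliver the allyl group to C3, between the chelated 2-OH and the allyloxy oxygen, because the hydrogen-bonded o-hydroxy ester fixes the ring double bonds as it does in 4-allyloxy-2-hydroxyaryl carbonyl compounds.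

Step 8
Reactants: 13 allyl 3-allyl-2,4-dihydroxy-6-(methoxymethoxy)benzoate; 8 chloromethyl methyl ether
Product: 14 allyl 3-allyl-2-hydroxy-4,6-bis(methoxymethoxy)benzoate
Conditions: MOMCl (1.2 equiv), K2CO3, acetone, rt
Reagents that add atoms: chloromethyl methyl ether, COCCl
Why: Williamson etherification should take the free 4-OH and leave the chelated 2-OH, which is flanked by the allyl and ester groups, untouched.

Step 9
Reactants: 14 allyl 3-allyl-2-hydroxy-4,6-bis(methoxymethoxy)benzoate
Product: 15 3-allyl-2-hydroxy-4,6-bis(methoxymethoxy)benzoic acid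
Conditions: Pd(PPh3)4 (5 mol%), morpholine, THF, rt; then cold aqueous citric acid; used at once
Reagents that add atoms: none
Why: Palladium-catalyzed allyl transfer to morpholine (Tsuji–Trost deallylation) should cleave only the allyl ester, since the C-allyl group cannot form a π-allyl complex, and it frees the decarboxylation-prone acid without heat or strong acid.

Step 10
Reactants: 15 3-allyl-2-hydroxy-4,6-bis(methoxymethoxy)benzoic acid; 9 7-allyl-8-(methoxymethoxy)-2,2-dimethyl-2H-chromene-6-carbaldehyde
Product: 17 rac-8-allyl-2-[7-allyl-8-(methoxymethoxy)-2,2-dimethyl-2H-chromen-6-yl]-5,7-bis(methoxymethoxy)-4H-1,3-benzodioxin-4-one, via bis(trimethylsilyl) derivative 16 (not isolated)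
Conditions: HMDS, TMSCl (cat.), CH2Cl2, 40 °C, evaporation; then 9, TMSOTf (10 mol%), CH2Cl2, −78 to −30 °C; pyridine quench
Reagents that add atoms: none
Why: Silyl triflate-catalyzed acetalization of the silyl ester/silyl ether with the aldehyde should close the 1,3-dioxin-4-one ring, driven by formation of hexamethyldisiloxane, as in the standard preparation of 1,3-dioxan-4-ones from silylated hydroxy acids; the acetal carbon is formed racemic, which is sufficient because it is ionized in step 12.

Step 11
Reactants: 17 rac-8-allyl-2-[7-allyl-8-(methoxymethoxy)-2,2-dimethyl-2H-chromen-6-yl]-5,7-bis(methoxymethoxy)-4H-1,3-benzodioxin-4-one; 18 dimethyltitanocene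
Product: 19 rac-8-allyl-2-[7-allyl-8-(methoxymethoxy)-2,2-dimethyl-2H-chromen-6-yl]-5,7-bis(methoxymethoxy)-4-methylene-4H-1,3-benzodioxine
Conditions: Cp2TiMe2 (2.5 equiv), toluene–THF, 70 °C, dark; filtration through basic alumina
Reagents that add atoms: dimethyltitanocene (Cp2TiMe2), C[Ti](C)(C1C=CC=C1)C1C=CC=C1
Why: Petasis methylenation should convert the lactone carbonyl into the exocyclic enol ether through the thermally generated titanocene methylidene, under non-acidic conditions that leave the acetal, the MOM ethers and the alkenes intact.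

Step 12
Reactants: 19 rac-8-allyl-2-[7-allyl-8-(methoxymethoxy)-2,2-dimethyl-2H-chromen-6-yl]-5,7-bis(methoxymethoxy)-4-methylene-4H-1,3-benzodioxine
Product: 21 (2S)-8-allyl-2-[7-allyl-8-(methoxymethoxy)-2,2-dimethyl-2H-chromen-6-yl]-5,7-bis(methoxymethoxy)chroman-4-one, via oxocarbenium–enol ion pair 20 (not isolated)
Conditions: 3,3′-bis(2,4,6-triisopropylphenyl)-1,1′-binaphthyl-2,2′-diyl N-triflylphosphoramide (10 mol%, of the handedness required for (2S)-21), 4 Å MS, toluene, −60 to −20 °C; Et3N quench
Reagents that add atoms: none
Why: Proposed new method: the chiral acid should open the enol acetal by heterolysis of the bond between the acetal carbon (the future C2) and the enol ether oxygen, giving contact ion pair 20 of an (E)-aryloxycarbenium ion, stabilized by O1 and by the para chromene oxygen of ring B, and the tethered aryl ketone enol, which is hydrogen-bonded to the chiral phosphoramidate; the enol carbon then attacks C2 and the proton returns to the catalyst, so both enantiomers of 19 converge on one planar intermediate. The closest known reaction types are the Lewis acid-promoted Petasis–Ferrier rearrangement of 4-methylene-1,3-dioxanes to tetrahydropyran-4-ones, the chiral phosphoric acid-catalyzed aza-Petasis–Ferrier rearrangement of hemiaminal vinyl ethers, and chiral Brønsted acid-catalyzed Prins and oxa-Pictet–Spengler cyclizations of oxocarbenium ions. Ring C closes in a 6-(enolendo)-endo-trig mode through a half-chair transition state with the ring B aryl group pseudo-equatorial. The C2 stereocenter is set by the chiral counter-anion, which should shield one enantiotopic face of the oxocarbenium ion while it holds the enol by a hydrogen bond. The step needs C-alkylation in preference to return by O-alkylation (which only regenerates 19, whereas C–C bond formation is irreversible), attack by the enol in preference to the two alkenes (secured by carrying terminal allyl groups in place of the more nucleophilic prenyl groups and by the proximity of the enol), and no later re-ionization of the product at C2 (secured by low temperature and the basic quench).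

Step 13
Reactants: 21 (2S)-8-allyl-2-[7-allyl-8-(methoxymethoxy)-2,2-dimethyl-2H-chromen-6-yl]-5,7-bis(methoxymethoxy)chroman-4-one
Product: 22 (2S)-8-allyl-2-(7-allyl-8-hydroxy-2,2-dimethyl-2H-chromen-6-yl)-5,7-dihydroxychroman-4-one
Conditions: HCl (1.25 M in MeOH), 40 °C
Reagents that add atoms: none
Why: Acid-catalyzed methanolysis of the three MOM acetals should free the phenols while the prenyl groups are still masked as acid-tolerant allyl groups, and the absence of base avoids the retro-oxa-Michael opening that would racemize C2.

Step 14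
Reactants: 22 (2S)-8-allyl-2-(7-allyl-8-hydroxy-2,2-dimethyl-2H-chromen-6-yl)-5,7-dihydroxychroman-4-one; 23 2-methylbut-2-ene
Product: 24 (2S)-5,7-dihydroxy-2-[8-hydroxy-2,2-dimethyl-7-(3-methylbut-2-en-1-yl)-2H-chromen-6-yl]-8-(3-methylbut-2-en-1-yl)chroman-4-one
Conditions: second-generation Grubbs catalyst RuCl2(=CHPh)(H2IMes)(PCy3) (10 mol%), 2-methylbut-2-ene/CH2Cl2, 40 °C
Reagents that add atoms: 2-methylbut-2-ene, CC=C(C)C
Why: Olefin cross-metathesis with excess 2-methylbut-2-ene should convert both terminal allyl groups into prenyl groups with loss of propene under neutral conditions that tolerate free phenols and do not touch C2; the hindered, conjugated chromene double bond is expected to stay out of the reaction.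

**Compound list**

1 | 3,4-dihydroxybenzaldehyde | O=Cc1ccc(O)c(O)c1 | starting material
2 | 3-chloro-3-methylbut-1-yne | CC(C)(Cl)C#C | starting material
3 | 3-hydroxy-4-[(2-methylbut-3-yn-2-yl)oxy]benzaldehyde | O=Cc1ccc(OC(C)(C)C#C)c(O)c1 | intermediate
4 | allyl bromide | C=CCBr | starting material
5 | 3-(allyloxy)-4-[(2-methylbut-3-yn-2-yl)oxy]benzaldehyde | O=Cc1ccc(OC(C)(C)C#C)c(OCC=C)c1 | intermediate
6 | 8-(allyloxy)-2,2-dimethyl-2H-chromene-6-carbaldehyde | CC1(C)C=Cc2cc(C=O)cc(OCC=C)c2O1 | intermediate
7 | 7-allyl-8-hydroxy-2,2-dimethyl-2H-chromene-6-carbaldehyde | CC1(C)C=Cc2cc(C=O)c(CC=C)c(O)c2O1 | intermediate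
8 | chloromethyl methyl ether | COCCl | starting material
9 | 7-allyl-8-(methoxymethoxy)-2,2-dimethyl-2H-chromene-6-carbaldehyde | CC1(C)C=Cc2cc(C=O)c(CC=C)c(OCOC)c2O1 | intermediate
10 | 2,4,6-trihydroxybenzoic acid | OC(=O)c1c(O)cc(O)cc1O | starting material
11 | allyl 4-(allyloxy)-2,6-dihydroxybenzoate | C=CCOC(=O)c1c(O)cc(OCC=C)cc1O | intermediate
12 | allyl 4-(allyloxy)-2-hydroxy-6-(methoxymethoxy)benzoate | C=CCOC(=O)c1c(O)cc(OCC=C)cc1OCOC | intermediate
13 | allyl 3-allyl-2,4-dihydroxy-6-(methoxymethoxy)benzoate | C=CCOC(=O)c1c(OCOC)cc(O)c(CC=C)c1O | intermediate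
14 | allyl 3-allyl-2-hydroxy-4,6-bis(methoxymethoxy)benzoate | C=CCOC(=O)c1c(OCOC)cc(OCOC)c(CC=C)c1O | intermediate
15 | 3-allyl-2-hydroxy-4,6-bis(methoxymethoxy)benzoic acid | OC(=O)c1c(OCOC)cc(OCOC)c(CC=C)c1O | intermediate
16 | trimethylsilyl 3-allyl-4,6-bis(methoxymethoxy)-2-(trimethylsilyloxy)benzoate | C[Si](C)(C)OC(=O)c1c(OCOC)cc(OCOC)c(CC=C)c1O[Si](C)(C)C | intermediate
17 | rac-8-allyl-2-[7-allyl-8-(methoxymethoxy)-2,2-dimethyl-2H-chromen-6-yl]-5,7-bis(methoxymethoxy)-4H-1,3-benzodioxin-4-one | O=C1OC(c2cc3C=CC(C)(C)Oc3c(OCOC)c2CC=C)Oc2c(CC=C)c(OCOC)cc(OCOC)c12 | intermediate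
18 | dimethyltitanocene (Cp2TiMe2) | C[Ti](C)(C1C=CC=C1)C1C=CC=C1 | starting material
19 | rac-8-allyl-2-[7-allyl-8-(methoxymethoxy)-2,2-dimethyl-2H-chromen-6-yl]-5,7-bis(methoxymethoxy)-4-methylene-4H-1,3-benzodioxine | C=C1OC(c2cc3C=CC(C)(C)Oc3c(OCOC)c2CC=C)Oc2c(CC=C)c(OCOC)cc(OCOC)c12 | intermediate
20 | oxocarbenium–enol ion pair (cation shown; the counter-ion is the anion of the chiral acid) | C=C(O)c1c(OCOC)cc(OCOC)c(CC=C)c1[O+]=Cc1cc2C=CC(C)(C)Oc2c(OCOC)c1CC=C | intermediate
21 | (2S)-8-allyl-2-[7-allyl-8-(methoxymethoxy)-2,2-dimethyl-2H-chromen-6-yl]-5,7-bis(methoxymethoxy)chroman-4-one | C=CCc1c([C@@H]2CC(=O)c3c(OCOC)cc(OCOC)c(CC=C)c3O2)cc2c(c1OCOC)OC(C)(C)C=C2 | intermediate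
22 | (2S)-8-allyl-2-(7-allyl-8-hydroxy-2,2-dimethyl-2H-chromen-6-yl)-5,7-dihydroxychroman-4-one | C=CCc1c([C@@H]2CC(=O)c3c(O)cc(O)c(CC=C)c3O2)cc2c(c1O)OC(C)(C)C=C2 | intermediate
23 | 2-methylbut-2-ene | CC=C(C)C | starting material
24 | (2S)-5,7-dihydroxy-2-[8-hydroxy-2,2-dimethyl-7-(3-methylbut-2-en-1-yl)-2H-chromen-6-yl]-8-(3-methylbut-2-en-1-yl)chroman-4-one | CC(C)=CCc1c([C@@H]2CC(=O)c3c(O)cc(O)c(CC=C(C)C)c3O2)cc2c(c1O)OC(C)(C)C=C2 | target

**Step count and risks**

Total step count: 14. Longest linear sequence: 10 steps (steps 5 to 14); the ring B branch (steps 1 to 4) joins at step 10.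

Steps most likely to fail:

1. Step 12 (Proposed new method). The ion pair may show poor facial discrimination, the oxocarbenium ion may be lost to adventitious water or to oligomerization before the enol closes the ring, or the product may racemize by re-ionization at C2. The fallback uses known chemistry and sets out from 15 and 9. Acid 15 would be treated with excess MeLi in THF to give the methyl ketone 1-[3-allyl-2-hydroxy-4,6-bis(methoxymethoxy)phenyl]ethanone F1. Claisen–Schmidt condensation of F1 with aldehyde 9 (KOH, EtOH) would give the 2′-hydroxychalcone (E)-1-[3-allyl-2-hydroxy-4,6-bis(methoxymethoxy)phenyl]-3-[7-allyl-8-(methoxymethoxy)-2,2-dimethyl-2H-chromen-6-yl]prop-2-en-1-one F2. Oxa-Michael ring closure (NaOAc, EtOH, reflux) would give the racemic flavanone rac-8-allyl-2-[7-allyl-8-(methoxymethoxy)-2,2-dimethyl-2H-chromen-6-yl]-5,7-bis(methoxymethoxy)chroman-4-one F3. Its enantiomers would be separated by preparative HPLC on a chiral stationary phase, and the (2S) enantiomer is 21, where the route is rejoined.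

2. Step 10. The acetalization equilibrium may be unfavorable for the electron-rich, ortho-substituted aldehyde, the product acetal may ionize under the silyl triflate, and acid 15 may decarboxylate. The fallback sets out from 9 and changes the electrophile and the driving force. Aldehyde 9 would first be converted (HC(OMe)3, PPTS, MeOH) into its dimethyl acetal 7-allyl-6-(dimethoxymethyl)-8-(methoxymethoxy)-2,2-dimethyl-2H-chromene F4. F4 would then be exchanged with acid 15 under mild proton catalysis (PPTS, toluene, 5 Å MS, 50 °C), with methanol removed by the sieves, as in the preparation of 2-aryl-1,3-dioxan-4-ones from hydroxy acids and aldehyde acetals. The product is 17, where the route is rejoined.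

3. Step 7. The allyl group may migrate to C5 instead of C3 if the hydrogen-bonded ester fixes the ring bonds less firmly than a ketone would. The fallback sets out from 11 and removes the regiochemical question by symmetry. The Claisen rearrangement would be run on the symmetric diol 11 (PhNEt2, 190 °C), whose two ortho carbons are equivalent, to give allyl 3-allyl-2,4,6-trihydroxybenzoate F5. Treatment with MOMCl (2.2 equiv) and K2CO3 in acetone should then etherify the free 4-OH and the less hindered 6-OH and leave the 2-OH, which is flanked by the allyl group and the ester. The product is 14, where the route is rejoined.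

**Further compounds**

F1 | step 12 | 1-[3-allyl-2-hydroxy-4,6-bis(methoxymethoxy)phenyl]ethanone | CC(=O)c1c(OCOC)cc(OCOC)c(CC=C)c1O
F2 | step 12 | (E)-1-[3-allyl-2-hydroxy-4,6-bis(methoxymethoxy)phenyl]-3-[7-allyl-8-(methoxymethoxy)-2,2-dimethyl-2H-chromen-6-yl]prop-2-en-1-one | O=C(/C=C/c1cc2C=CC(C)(C)Oc2c(OCOC)c1CC=C)c1c(OCOC)cc(OCOC)c(CC=C)c1O
F3 | step 12 | rac-8-allyl-2-[7-allyl-8-(methoxymethoxy)-2,2-dimethyl-2H-chromen-6-yl]-5,7-bis(methoxymethoxy)chroman-4-one | C=CCc1c(C2CC(=O)c3c(OCOC)cc(OCOC)c(CC=C)c3O2)cc2c(c1OCOC)OC(C)(C)C=C2
F4 | step 10 | 7-allyl-6-(dimethoxymethyl)-8-(methoxymethoxy)-2,2-dimethyl-2H-chromene | COC(OC)c1cc2C=CC(C)(C)Oc2c(OCOC)c1CC=C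
F5 | step 7 | allyl 3-allyl-2,4,6-trihydroxybenzoate | C=CCOC(=O)c1c(O)cc(O)c(CC=C)c1O
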